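**Retrosynthetic overview**

- Numbering: C1 is the lactone carbonyl, C2–C5 the ring carbons, C6–C20 the chain. The carbinols C5, C7, C9, C11 are syn, anti, syn, so the C5–C11 segment is C2-symmetric about C8 and its anti C7/C9 diol core (C6–C10) has homotopic ends.
- Bonds C10–C11 and C5–C6 are cut: (2R,4R)-1,2:4,5-diepoxypentane (C6–C10) is opened in turn by lithiated 2-nonyl-1,3-dithiane (C11–C20) and lithiated 2-[2-(benzyloxy)ethyl]-1,3-dithiane (C3–C5).
- The dithiane carbons C5 and C11 become ketones, each β to a carbinol, and one double boron-chelate reduction sets both outer centres syn to C7 and C9.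
- C1–C2 come from a malonate half ester added to the C3 acid (bond C2–C3).
- Rings: two temporary 1,3-dioxanes (C5/C7 and C9/C11 acetonides) are formed first; the only ring of the target, the six-membered lactone ring (ring O, C1–C5), is closed last through the O–C1 bond.

Key step: step 5

Assumption: the target is made as the drawn enol tautomer (4-hydroxy-5,6-dihydro-2H-pyran-2-one), the expected resting form of the 3-oxo-δ-lactone; 1,5-dichloropentane-2,4-dione is treated as purchasable.

**Route**

Step 1
Reactants: 1 1,5-dichloropentane-2,4-dione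
Product: 2 (2R,4R)-1,5-dichloropentane-2,4-diol
Conditions: H2 (85 bar), RuCl2[(S)-BINAP] (0.3 mol %), MeOH, 80 °C; recrystallise
Reagents that add atoms: none
Why: Noyori asymmetric hydrogenation of a 1,3-diketone, in which the catalyst sets both carbinol centres in the same sense so that the anti (C2-symmetric) diol should dominate and recrystallisation should remove meso diol; the (S) ligand is chosen by analogy with 4-chloro-3-oxobutanoates, where it delivers the (R) chlorohydrin, and the sense is to be confirmed by optical rotation before going on.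

Step 2
Reactants: 2 (2R,4R)-1,5-dichloropentane-2,4-diol
Product: 3 (2R,4R)-1,2:4,5-diepoxypentane
Conditions: KOH (powdered), Et2O, rt; distil
Reagents that add atoms: none
Why: double intramolecular Williamson etherification (3-exo-tet) in which each alkoxide displaces chloride at its own CH2, so neither carbinol centre is touched and the R,R configuration is kept.

Step 3
Reactants: 4 decanal; 5 propane-1,3-dithiol
Product: 6 2-nonyl-1,3-dithiane
Conditions: BF3·OEt2 (0.2 equiv), CH2Cl2, 0 °C → rt
Reagents that add atoms: none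
Why: Lewis acid catalysed dithioacetalisation of an unhindered aldehyde, driven by formation of the six-membered dithiane.

Step 4
Reactants: 7 3-(benzyloxy)propanal; 5 propane-1,3-dithiol
Product: 8 2-[2-(benzyloxy)ethyl]-1,3-dithiane
Conditions: BF3·OEt2 (0.2 equiv), CH2Cl2, −20 → 0 °C
Reagents that add atoms: none
Why: the same dithioacetalisation, run cold so that the β-benzyloxy aldehyde does not eliminate benzyl alcohol; the benzyl ether is stable to BF3·OEt2 at this temperature.

Step 5
Reactants: 6 2-nonyl-1,3-dithiane; 3 (2R,4R)-1,2:4,5-diepoxypentane; 8 2-[2-(benzyloxy)ethyl]-1,3-dithiane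
Product: 12 (2R,4R)-1-{2-[2-(benzyloxy)ethyl]-1,3-dithian-2-yl}-5-(2-nonyl-1,3-dithian-2-yl)pentane-2,4-diol, via 2-lithio-2-nonyl-1,3-dithiane 9 (not isolated), via lithium epoxy alkoxide 10 (not isolated), via lithiated benzyloxyethyl dithiane 11 (not isolated)
Conditions: 6, n-BuLi, THF, −25 °C; add dropwise to 3 (3 equiv), THF, −25 °C; strip THF and surplus 3 (0 °C, 0.1 mbar, cold trap); THF/DMPU, then 8 prelithiated with n-BuLi (1.5 equiv, THF, −25 °C), −78 → 0 °C; aq NH4Cl
Reagents that add atoms: none
Why: Each 2-lithio-1,3-dithiane is a sulfur-stabilised carbanion (Corey–Seebach umpolung) that opens a terminal epoxide by SN2 attack at its CH2 carbon, first C10 (bond C10–C11), then C6 (bond C5–C6); the closest known reaction type is the stepwise two-directional opening of this C2-symmetric bis-epoxide by lithiated dithianes. No ring is closed and no stereocentre is created, because attack is at CH2 and C7 and C9 keep the configuration set in step 1. The two epoxide termini of 3 are homotopic, so 9 gives the same epoxy alkoxide 10 whichever end it attacks, and 11 then finds a single electrophilic site. The selectivity needed is mono- over double opening by 9, which is secured by slow inverse addition of 9 to a threefold excess of 3 and by removing the volatile surplus of 3 before 11 is added; terminal regioselectivity follows from the unhindered CH2 carbons. The lithium alkoxide of 10 should not attack its own epoxide at or below 0 °C, since that would need a 4-exo or a 5-endo closure, and DMPU is held back to the second stage, where it speeds up the opening by 11.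

Step 6
Reactants: 12 (2R,4R)-1-{2-[2-(benzyloxy)ethyl]-1,3-dithian-2-yl}-5-(2-nonyl-1,3-dithian-2-yl)pentane-2,4-diol
Product: 13 (5R,7R)-1-(benzyloxy)-5,7-dihydroxyoctadecane-3,9-dione
Conditions: MeI (excess), CaCO3, MeCN/H2O (9:1), 40 °C; crude product used at once
Reagents that add atoms: water, O
Why: alkylative dithiane hydrolysis, in which S-methylation turns each thioacetal sulfur into a leaving group and water captures the thionium ion; CaCO3 keeps the medium neutral so that the β-hydroxy ketones should neither eliminate nor ketalise, and the benzyl ether and both carbinol centres are untouched.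

Step 7
Reactants: 13 (5R,7R)-1-(benzyloxy)-5,7-dihydroxyoctadecane-3,9-dione
Product: 15 (3S,5S,7S,9S)-1-(benzyloxy)octadecane-3,5,7,9-tetrol, via bis(diethylborinate) chelate 14 (not isolated)
Conditions: Et2BOMe (2.4 equiv), THF/MeOH (4:1), −78 °C; NaBH4, −78 °C; AcOH quench; MeOH co-evaporation
Reagents that add atoms: none
Why: Narasaka–Prasad reduction run at both ends of one molecule: each carbinol oxygen carries a BEt2 group that chelates its own β-carbonyl in a six-membered half-chair and external hydride adds axially to give the syn 1,3-diol, so target C5 is set by C7 and target C11 by C9 (the descriptors change to S only because the CIP priorities change).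

Step 8
Reactants: 15 (3S,5S,7S,9S)-1-(benzyloxy)octadecane-3,5,7,9-tetrol
Product: 16 (4S,6S)-4-[2-(benzyloxy)ethyl]-6-{[(4S,6S)-2,2-dimethyl-6-nonyl-1,3-dioxan-4-yl]methyl}-2,2-dimethyl-1,3-dioxane
Conditions: 2,2-dimethoxypropane, PPTS (cat.), CH2Cl2, rt
Reagents that add atoms: 2,2-dimethoxypropane, COC(C)(C)OC
Why: acid-catalysed transketalisation under thermodynamic control, in which the two syn diols (C5/C7 and C9/C11) form chair dioxanes with equatorial substituents while an acetonide over the anti C7/C9 pair would need a twist-boat, so the bis(syn-acetonide) should be the resting product; the 13C shifts of the acetonide methyl groups offer a check of both syn relationships at this stage.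

Step 9
Reactants: 16 (4S,6S)-4-[2-(benzyloxy)ethyl]-6-{[(4S,6S)-2,2-dimethyl-6-nonyl-1,3-dioxan-4-yl]methyl}-2,2-dimethyl-1,3-dioxane
Product: 17 2-[(4S,6S)-6-{[(4S,6S)-2,2-dimethyl-6-nonyl-1,3-dioxan-4-yl]methyl}-2,2-dimethyl-1,3-dioxan-4-yl]ethan-1-ol
Conditions: H2 (1 atm), Pd(OH)2/C, EtOAc, rt
Reagents that add atoms: none
Why: hydrogenolysis of the benzyl ether in a neutral solvent, which leaves both acetonides and all four carbinol centres alone.

Step 10
Reactants: 17 2-[(4S,6S)-6-{[(4S,6S)-2,2-dimethyl-6-nonyl-1,3-dioxan-4-yl]methyl}-2,2-dimethyl-1,3-dioxan-4-yl]ethan-1-ol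
Product: 18 [(4R,6R)-6-{[(4S,6S)-2,2-dimethyl-6-nonyl-1,3-dioxan-4-yl]methyl}-2,2-dimethyl-1,3-dioxan-4-yl]acetic acid
Conditions: TEMPO (cat.), NaOCl (cat.), NaClO2, MeCN/sodium phosphate buffer (pH 6.7), 35 °C; acidify to pH 4, extract
Reagents that add atoms: sodium chlorite NaClO2, [Na+].[O-]Cl=O
Why: TEMPO-catalysed oxidation of the primary alcohol to the aldehyde with in situ chlorite oxidation to the acid; the near-neutral buffer spares the acetonides and the β-alkoxy aldehyde is consumed as it forms, so it should not eliminate (the descriptors of the C5/C7 dioxane change to R only through CIP priority).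

Step 11
Reactants: 18 [(4R,6R)-6-{[(4S,6S)-2,2-dimethyl-6-nonyl-1,3-dioxan-4-yl]methyl}-2,2-dimethyl-1,3-dioxan-4-yl]acetic acid
Product: 20 ethyl 4-[(4R,6R)-6-{[(4S,6S)-2,2-dimethyl-6-nonyl-1,3-dioxan-4-yl]methyl}-2,2-dimethyl-1,3-dioxan-4-yl]-3-oxobutanoate, via acyl imidazolide 19 (not isolated)
Conditions: CDI, THF, rt; Mg(O2CCH2CO2Et)2, THF, rt → 40 °C; cold 0.5 M HCl wash
Reagents that add atoms: magnesium bis(ethyl malonate) Mg(O2CCH2CO2Et)2, CCOC(=O)CC(=O)[O-].CCOC(=O)CC(=O)[O-].[Mg+2]
Why: Masamune–Brooks two-carbon homologation, in which CDI activates the acid as its imidazolide and the magnesium malonate half-ester is C-acylated and loses CO2 to give the β-keto ester (C2 and C1) under neutral conditions that the acetonides tolerate.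

Step 12
Reactants: 20 ethyl 4-[(4R,6R)-6-{[(4S,6S)-2,2-dimethyl-6-nonyl-1,3-dioxan-4-yl]methyl}-2,2-dimethyl-1,3-dioxan-4-yl]-3-oxobutanoate
Product: 22 (6R)-4-hydroxy-6-[(2R,4S,6S)-2,4,6-trihydroxypentadecyl]-5,6-dihydro-2H-pyran-2-one, via tetraol keto ester 21 (not isolated)
Conditions: 1 M HCl, THF, rt; then aq NaOH to pH 12, 0 °C → rt; then 1 M HCl to pH 2; EtOAc extraction, reversed-phase chromatography
Reagents that add atoms: none
Why: aqueous acid hydrolyses both acetonides, and in dilute base the C5 hydroxyl of the δ-hydroxy β-keto ester displaces ethoxide at C1 (6-exo-trig lactonisation) with formation of the stabilised enolate of the 3-oxo lactone as driving force, acidification then giving the enol lactone; no C–O bond at a stereocentre is broken, so C5, C7, C9 and C11 keep their configuration.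

**Compound list**

1 | 1,5-dichloropentane-2,4-dione | ClCC(=O)CC(=O)CCl | starting material
2 | (2R,4R)-1,5-dichloropentane-2,4-diol | ClC[C@H](O)C[C@@H](O)CCl | intermediate
3 | (2R,4R)-1,2:4,5-diepoxypentane | C1O[C@@H]1C[C@@H]1CO1 | intermediate
4 | decanal | CCCCCCCCCC=O | starting material
5 | propane-1,3-dithiol | SCCCS | starting material
6 | 2-nonyl-1,3-dithiane | CCCCCCCCCC1SCCCS1 | intermediate
7 | 3-(benzyloxy)propanal | O=CCCOCc1ccccc1 | starting material
8 | 2-[2-(benzyloxy)ethyl]-1,3-dithiane | c1ccccc1COCCC1SCCCS1 | intermediate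
9 | 2-lithio-2-nonyl-1,3-dithiane | [Li]C1(CCCCCCCCC)SCCCS1 | intermediate
10 | lithium (2R)-1-(2-nonyl-1,3-dithian-2-yl)-3-[(2R)-oxiran-2-yl]propan-2-olate | CCCCCCCCCC1(SCCCS1)C[C@H](O[Li])C[C@@H]1CO1 | intermediate
11 | 2-lithio-2-[2-(benzyloxy)ethyl]-1,3-dithiane | [Li]C1(CCOCc2ccccc2)SCCCS1 | intermediate
12 | (2R,4R)-1-{2-[2-(benzyloxy)ethyl]-1,3-dithian-2-yl}-5-(2-nonyl-1,3-dithian-2-yl)pentane-2,4-diol | CCCCCCCCCC1(SCCCS1)C[C@H](O)C[C@@H](O)CC1(CCOCc2ccccc2)SCCCS1 | intermediate
13 | (5R,7R)-1-(benzyloxy)-5,7-dihydroxyoctadecane-3,9-dione | CCCCCCCCCC(=O)C[C@H](O)C[C@@H](O)CC(=O)CCOCc1ccccc1 | intermediate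
14 | bis(diethylborinate) of 13, (5R,7R)-1-(benzyloxy)-5,7-bis[(diethylboranyl)oxy]octadecane-3,9-dione | CCCCCCCCCC(=O)C[C@H](OB(CC)CC)C[C@@H](OB(CC)CC)CC(=O)CCOCc1ccccc1 | intermediate
15 | (3S,5S,7S,9S)-1-(benzyloxy)octadecane-3,5,7,9-tetrol | CCCCCCCCC[C@H](O)C[C@H](O)C[C@@H](O)C[C@@H](O)CCOCc1ccccc1 | intermediate
16 | (4S,6S)-4-[2-(benzyloxy)ethyl]-6-{[(4S,6S)-2,2-dimethyl-6-nonyl-1,3-dioxan-4-yl]methyl}-2,2-dimethyl-1,3-dioxane | CCCCCCCCC[C@H]1C[C@@H](C[C@@H]2C[C@H](CCOCc3ccccc3)OC(C)(C)O2)OC(C)(C)O1 | intermediate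
17 | 2-[(4S,6S)-6-{[(4S,6S)-2,2-dimethyl-6-nonyl-1,3-dioxan-4-yl]methyl}-2,2-dimethyl-1,3-dioxan-4-yl]ethan-1-ol | CCCCCCCCC[C@H]1C[C@@H](C[C@@H]2C[C@H](CCO)OC(C)(C)O2)OC(C)(C)O1 | intermediate
18 | [(4R,6R)-6-{[(4S,6S)-2,2-dimethyl-6-nonyl-1,3-dioxan-4-yl]methyl}-2,2-dimethyl-1,3-dioxan-4-yl]acetic acid | CCCCCCCCC[C@H]1C[C@@H](C[C@@H]2C[C@H](CC(=O)O)OC(C)(C)O2)OC(C)(C)O1 | intermediate
19 | acyl imidazolide of 18, 2-[(4R,6R)-6-{[(4S,6S)-2,2-dimethyl-6-nonyl-1,3-dioxan-4-yl]methyl}-2,2-dimethyl-1,3-dioxan-4-yl]-1-(imidazol-1-yl)ethan-1-one | CCCCCCCCC[C@H]1C[C@@H](C[C@@H]2C[C@H](CC(=O)n3ccnc3)OC(C)(C)O2)OC(C)(C)O1 | intermediate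
20 | ethyl 4-[(4R,6R)-6-{[(4S,6S)-2,2-dimethyl-6-nonyl-1,3-dioxan-4-yl]methyl}-2,2-dimethyl-1,3-dioxan-4-yl]-3-oxobutanoate | CCCCCCCCC[C@H]1C[C@@H](C[C@@H]2C[C@H](CC(=O)CC(=O)OCC)OC(C)(C)O2)OC(C)(C)O1 | intermediate
21 | ethyl (5R,7R,9S,11S)-5,7,9,11-tetrahydroxy-3-oxoicosanoate | CCCCCCCCC[C@H](O)C[C@H](O)C[C@@H](O)C[C@@H](O)CC(=O)CC(=O)OCC | intermediate
22 | (6R)-4-hydroxy-6-[(2R,4S,6S)-2,4,6-trihydroxypentadecyl]-5,6-dihydro-2H-pyran-2-one | CCCCCCCCC[C@H](O)C[C@H](O)C[C@@H](O)C[C@@H]1CC(O)=CC(=O)O1 | target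

**Step count and risks**

Total step count: 12. Longest linear sequence: 10 steps (steps 1, 2 and 5 to 12, from 1 to 22).

Steps most likely to fail:

Step 5. Mono-selectivity may be lost in the first opening, either by double opening by 9 or by oligomerisation of alkoxide 10 while THF and surplus 3 are stripped, and this would erode the three-component union. The fallback gives up the one-flask union and sets out from 3 and 6. Anion 9 is added to excess 3 as before, the mixture is quenched with aq NH4Cl, surplus 3 is recovered by distillation and the neutral epoxy alcohol (2R)-1-(2-nonyl-1,3-dithian-2-yl)-3-[(2R)-oxiran-2-yl]propan-2-ol F1 is purified by chromatography. F1 is then treated with 2.2 equiv of lithiated 8 in THF/DMPU (−78 → 0 °C), the first equivalent serving to deprotonate the hydroxyl, which comes back to the route at 12.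

Step 6. During the double hydrolysis the C7 and C9 hydroxyls may capture the sulfonium or thionium intermediates or the freed carbonyls (cyclic O,S-ketals, hemiketals, bridged ketals), or the new β-hydroxy ketones may eliminate. The fallback sets out from 12 and unmasks the ketones while the carbinols are blocked. TESOTf and 2,6-lutidine in CH2Cl2 give (2R,4R)-1-{2-[2-(benzyloxy)ethyl]-1,3-dithian-2-yl}-5-(2-nonyl-1,3-dithian-2-yl)-2,4-bis[(triethylsilyl)oxy]pentane F2. MeI and CaCO3 in aqueous MeCN then give (5R,7R)-1-(benzyloxy)-5,7-bis[(triethylsilyl)oxy]octadecane-3,9-dione F3, in which no hydroxyl can intercept an intermediate. Buffered HF·pyridine in THF/pyridine at 0 °C removes the silyl groups, and the route is rejoined at 13, which is taken at once into step 7.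

Step 12. After acetonide removal the C3 ketone may be tied up as a six-membered hemiketal by the C7 hydroxyl, the β-hydroxy ketone may dehydrate in acid, or saponification and decarboxylation may outrun lactonisation in base. The fallback sets out from 18 and avoids any basic stage. CDI followed by Mg(O2CCH2CO2tBu)2 gives tert-butyl 4-[(4R,6R)-6-{[(4S,6S)-2,2-dimethyl-6-nonyl-1,3-dioxan-4-yl]methyl}-2,2-dimethyl-1,3-dioxan-4-yl]-3-oxobutanoate F4. TFA in CH2Cl2 with a little water (0 °C → rt) removes both acetonides, cleaves the tert-butyl ester by alkyl–oxygen fission and should close the lactone in the same acidic medium, arriving at 22.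

Further compounds
F1 | step 5 | (2R)-1-(2-nonyl-1,3-dithian-2-yl)-3-[(2R)-oxiran-2-yl]propan-2-ol | CCCCCCCCCC1(SCCCS1)C[C@H](O)C[C@@H]1CO1
F2 | step 6 | (2R,4R)-1-{2-[2-(benzyloxy)ethyl]-1,3-dithian-2-yl}-5-(2-nonyl-1,3-dithian-2-yl)-2,4-bis[(triethylsilyl)oxy]pentane | CCCCCCCCCC1(SCCCS1)C[C@H](O[Si](CC)(CC)CC)C[C@@H](O[Si](CC)(CC)CC)CC1(CCOCc2ccccc2)SCCCS1
F3 | step 6 | (5R,7R)-1-(benzyloxy)-5,7-bis[(triethylsilyl)oxy]octadecane-3,9-dione | CCCCCCCCCC(=O)C[C@H](O[Si](CC)(CC)CC)C[C@@H](O[Si](CC)(CC)CC)CC(=O)CCOCc1ccccc1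
F4 | step 12 | tert-butyl 4-[(4R,6R)-6-{[(4S,6S)-2,2-dimethyl-6-nonyl-1,3-dioxan-4-yl]methyl}-2,2-dimethyl-1,3-dioxan-4-yl]-3-oxobutanoate | CCCCCCCCC[C@H]1C[C@@H](C[C@@H]2C[C@H](CC(=O)CC(=O)OC(C)(C)C)OC(C)(C)O2)OC(C)(C)O1
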